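**Retrosynthetic overview**

1. Cembrane-type numbering is used: C1 carries the isopropyl group, C2=C3 is the E-alkene, C4 the tertiary carbinol, C6 the ketone, C8 the methyl-bearing CH, C11 the formate carbinol, C12 the methyl-bearing oxolane carbon and C20 its methyl.
2. The C11–C12 bond is made last among the skeletal C–C bonds, by a Ni/Cr-mediated alkenyl–aldehyde ring closure of an open-chain enol triflate aldehyde. This closes the 14-membered carbocycle first; the oxolane (C1–O–C12) is closed second by transannular Markovnikov hydroalkoxylation, and the formate is put on last.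
3. The enabling feature is C12 itself. It is the oxolane carbon that bears both the ring oxygen and the C20 methyl next to the C11 carbinol, so it is the hydroalkoxylation retron of an exocyclic C12=C20 methylene. C12 can therefore enter the ring closure as an sp2 alkenyl nucleophile made from a methyl ketone, and C11 as an aldehyde.
4. The open chain comes from (R)-terpinen-4-ol (isopropyl, C1–C3, C12–C14, C20, by ozonolysis), a three-carbon ylide (C4, C5, C18; Sharpless epoxidation sets C4) and (S)-citronellal (C6–C11, C19; joined as its dithiane anion to a C4–C5 epoxide).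
5. Stereochemical plan: C1 and C8 come from the chiral pool, C4 from the epoxidation catalyst, C11 from a chiral ligand on chromium, and C12 from C1 through the cis-bridge constraint of the oxolane.

Key step: step 16

Remark: (R)-(−)-terpinen-4-ol and (S)-(−)-citronellal are assumed to be available commercially in high enantiomeric purity; the chiral oxazoline–sulfonamide ligand of step 16 is a known compound, used in the antipode that directs Si-face addition.

**Route**

Step 1
Reactants: 1 (R)-(−)-terpinen-4-ol
Product: 2 (R)-terpinen-4-yl triethylsilyl ether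
Conditions: TESOTf, 2,6-lutidine, CH2Cl2, 0 °C to rt
Reagents that add atoms: triethylsilyl trifluoromethanesulfonate, CC[Si](CC)(CC)OS(=O)(=O)C(F)(F)F
Why: Silylation of the hindered tertiary alcohol with a silyl triflate keeps the later γ-hydroxy ketone from closing to a lactol; no stereocentre is touched.

Step 2
Reactants: 2 (R)-terpinen-4-yl triethylsilyl ether
Product: 4 (3R)-keto aldehyde, via ozonide 3 (not isolated)
Conditions: O3, CH2Cl2, −78 °C; then Me2S, −78 °C to rt
Reagents that add atoms: ozone, [O-][O+]=O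
Why: Ozonolysis of the only alkene with reductive work-up should open the ring to the C3 aldehyde arm and the C12 methyl ketone arm on the intact C1 stereocentre.

Step 3
Reactants: 4 (3R)-keto aldehyde
Product: 5 (2E,5R)-keto enoate
Conditions: Ph3P=C(CH3)CO2Et, CH2Cl2, rt to 40 °C
Reagents that add atoms: ethyl 2-(triphenylphosphoranylidene)propanoate, CCOC(=O)C(C)=P(c1ccccc1)(c1ccccc1)c1ccccc1
Why: Wittig reaction of a stabilised α-methyl ylide should take the aldehyde and leave the methyl ketone, and should give the E-trisubstituted enoate that brings in C4, C5 and C18.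

Step 4
Reactants: 5 (2E,5R)-keto enoate
Product: 6 (2E,5R)-dimethyl ketal enoate
Conditions: HC(OMe)3, MeOH, PPTS (cat.), rt
Reagents that add atoms: trimethyl orthoformate, COC(OC)OC
Why: Ketalisation masks the C12 ketone against the hydride and the dithiane anion used later; the hindered tertiary silyl ether should survive the mild acid.

Step 5
Reactants: 6 (2E,5R)-dimethyl ketal enoate
Product: 7 (2E,5R)-allylic alcohol
Conditions: DIBAL-H, CH2Cl2, −78 °C; aq. Rochelle salt
Reagents that add atoms: none
Why: 1,2-Reduction of the enoate by DIBAL-H should give the (E)-2-methyl allylic alcohol needed for the directed epoxidation.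

Step 6
Reactants: 7 (2E,5R)-allylic alcohol
Product: 8 (2S,3S)-epoxy alcohol
Conditions: Ti(OiPr)4 (cat.), L-(+)-diethyl tartrate, t-BuOOH, 4 Å MS, CH2Cl2, −20 °C
Reagents that add atoms: tert-butyl hydroperoxide, CC(C)(C)OO
Why: Sharpless asymmetric epoxidation; the titanium L-(+)-tartrate catalyst should deliver oxygen to the face that gives the (2S,3S)-epoxide and so sets the C4 configuration, the remote C1 centre having no say.

Step 7
Reactants: 8 (2S,3S)-epoxy alcohol
Product: 10 (2R,3E,5S)-allylic 1,2-diol, via hydroxy selenide 9 (not isolated)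
Conditions: (PhSe)2, NaBH4, EtOH, rt to 60 °C; then THF, pyridine, 30% H2O2, 0 °C to rt
Reagents that add atoms: none
Why: Selenolate should open the epoxide by SN2 at C3, the only epoxide carbon that is not fully substituted, and the selenoxide syn-elimination can only use the C2 hydrogens, so it should give the E-C2=C3 alkene and the tertiary C4 carbinol with its C–O bond untouched.

Step 8
Reactants: 10 (2R,3E,5S)-allylic 1,2-diol
Product: 12 (2R)-alkenyl epoxide, via monotosylate 11 (not isolated)
Conditions: NaH, N-tosylimidazole, THF, 0 °C to rt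
Reagents that add atoms: none
Why: Selective sulfonylation of the primary hydroxyl followed by intramolecular Williamson closure from the tertiary alkoxide should give the terminal epoxide with C4 retained.

Step 9
Reactants: 13 (S)-(−)-citronellal
Product: 14 (S)-citronellal 1,3-dithiane
Conditions: HS(CH2)3SH, I2 (cat.), CH2Cl2, rt
Reagents that add atoms: propane-1,3-dithiol, SCCCS
Why: Mild dithioacetalisation should be much faster than the carbonyl-ene cyclisation of citronellal and turns C6 into an acyl anion equivalent; C8 is not touched.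

Step 10
Reactants: 14 (S)-citronellal 1,3-dithiane; 12 (2R)-alkenyl epoxide
Product: 16 dithiane tertiary alcohol, via lithiodithiane 15 (not isolated)
Conditions: 14, t-BuLi, THF/HMPA, −78 °C; then 12, −78 to −20 °C; H2O
Reagents that add atoms: none
Why: Corey–Seebach alkylation: the 2-lithio-1,3-dithiane should open the epoxide at the CH2 terminus (C5), because C4 is fully substituted and SN2′ attack at C2 is blocked by the quaternary C1, forming the C5–C6 bond with C4 retained.

Step 11
Reactants: 16 dithiane tertiary alcohol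
Product: 17 methyl ketone
Conditions: PPTS (cat.), acetone/H2O, rt
Reagents that add atoms: water, O
Why: Mild acetal hydrolysis should release the C12 methyl ketone while the dithiane, the tertiary silyl ether and the tertiary allylic alcohol stay intact.

Step 12
Reactants: 17 methyl ketone
Product: 18 enol triflate
Conditions: KHMDS (2.2 equiv), THF, −78 °C; then PhNTf2, −78 to −40 °C
Reagents that add atoms: N-phenylbis(trifluoromethanesulfonimide), O=S(=O)(N(c1ccccc1)S(=O)(=O)C(F)(F)F)C(F)(F)F
Why: Kinetic deprotonation at the less hindered methyl group (C20) and O-sulfonylation of the enolate should give the 2-triflyloxy-1-alkene, the dithiane keeping C6 from enolising.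

Step 13
Reactants: 18 enol triflate
Product: 19 β-hydroxy ketone
Conditions: MeI, CaCO3, MeCN/H2O, 40 °C
Reagents that add atoms: water, O
Why: S-Alkylative hydrolysis of the dithiane under buffered conditions should unveil the C6 ketone without retro-aldol cleavage or loss of the enol triflate.

Step 14
Reactants: 19 β-hydroxy ketone
Product: 20 keto diol
Conditions: HF·pyridine, pyridine, THF, 0 °C to rt
Reagents that add atoms: none
Why: Fluoride-mediated desilylation should free the C1 hydroxyl under conditions that are neither basic enough for retro-aldol cleavage nor acidic enough to ionise the tertiary allylic alcohols.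

Step 15
Reactants: 20 keto diol
Product: 22 open-chain keto aldehyde, via vicinal diol 21 (not isolated)
Conditions: OsO4 (cat.), NMO, acetone/H2O, 0 °C; then NaIO4, THF/H2O, rt
Reagents that add atoms: N-methylmorpholine N-oxide, C[N+]1([O-])CCOCC1
Why: Dihydroxylation and periodate cleavage should take only the electron-rich trisubstituted alkene, as the E-C2=C3 alkene lies between two quaternary carbons and the enol triflate is electron-poor, and so give the C11 aldehyde.

Step 16
Reactants: 22 open-chain keto aldehyde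
Product: 23 macrocyclic triol (1S,2E,4S,8S,11R)-1,4,11-trihydroxycembra-2,12(20)-dien-6-one
Conditions: CrCl2, chiral oxazoline–sulfonamide ligand, Et3N, NiCl2 (cat.), THF, rt, slow addition of 22 to ca. 2 mM; aqueous work-up
Reagents that add atoms: none
Why: Ni(0) inserts into the C12–OTf bond, the alkenyl group passes to Cr(III), and the C12 alkenylchromium adds to the C11 aldehyde (Nozaki–Hiyama–Kishi reaction). The closest known reaction type is the Ni/Cr-mediated macrocyclisation of alkenyl iodide or triflate aldehydes, including variants with chiral sulfonamide ligands on chromium. The 14-membered carbocycle closes by a 14-exo-trig addition to the C=O group. C11 is the only new stereocentre and should be set by the chiral ligand on chromium (Si-face addition gives 11R), since no existing stereocentre is closer than three bonds to either reacting carbon. The step needs attack on the aldehyde and not on the C6 ketone, and tolerance of the two tertiary hydroxyls; both are inherent to alkenylchromium(III) reagents. Ring closure over oligomerisation is secured by slow addition at high dilution and helped by the E-C2=C3 alkene between two quaternary carbons, which limits the freedom of the chain.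

Step 17
Reactants: 23 macrocyclic triol
Product: 24 oxolane alcohol (1S,2E,4S,8S,11R,12S)-1,12-epoxy-4,11-dihydroxycembr-2-en-6-one
Conditions: Co(salen) catalyst (cat.), N-fluoro-2,4,6-trimethylpyridinium triflate, PhSiH3, PhCF3, 0 °C to rt
Reagents that add atoms: none
Why: Cobalt-hydride hydrogen-atom transfer to the 1,1-disubstituted C12=C20 alkene gives the tertiary C12 radical, which is oxidised and captured by the C1 hydroxyl in a 5-exo Markovnikov hydroalkoxylation (Mukaiyama-type radical-polar crossover); C12 (12S) should follow from C1 because only the cis-bridged oxolane can be spanned by the ten-carbon C2–C11 bridge.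

Step 18
Reactants: 24 oxolane alcohol
Product: 25 CNP0176107.1
Conditions: acetic formic anhydride, pyridine, CH2Cl2, 0 °C
Reagents that add atoms: acetic formic anhydride, CC(=O)OC=O
Why: O-Formylation with the mixed anhydride should take the secondary C11 hydroxyl and leave the tertiary C4 hydroxyl, under conditions too mild for retro-aldol cleavage.

**Compound list**

1 | (R)-(−)-terpinen-4-ol, (1R)-4-methyl-1-(propan-2-yl)cyclohex-3-en-1-ol | CC(C)[C@]1(CCC(C)=CC1)O | starting material
2 | triethyl{[(1R)-4-methyl-1-(propan-2-yl)cyclohex-3-en-1-yl]oxy}silane | CC(C)[C@]1(CCC(C)=CC1)O[Si](CC)(CC)CC | intermediate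
3 | secondary ozonide (1,2,4-trioxolane) of 2, mixture at the two new bridgeheads | CC(C)[C@@]1(O[Si](CC)(CC)CC)CCC2(C)OOC(C1)O2 | intermediate
4 | (3R)-6-oxo-3-(propan-2-yl)-3-[(triethylsilyl)oxy]heptanal | CC(C)[C@](CCC(C)=O)(O[Si](CC)(CC)CC)CC=O | intermediate
5 | ethyl (2E,5R)-2-methyl-8-oxo-5-(propan-2-yl)-5-[(triethylsilyl)oxy]non-2-enoate | CC(C)[C@](CCC(C)=O)(O[Si](CC)(CC)CC)C/C=C(\C)C(=O)OCC | intermediate
6 | ethyl (2E,5R)-8,8-dimethoxy-2-methyl-5-(propan-2-yl)-5-[(triethylsilyl)oxy]non-2-enoate | CC(C)[C@](CCC(C)(OC)OC)(O[Si](CC)(CC)CC)C/C=C(\C)C(=O)OCC | intermediate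
7 | (2E,5R)-8,8-dimethoxy-2-methyl-5-(propan-2-yl)-5-[(triethylsilyl)oxy]non-2-en-1-ol | CC(C)[C@](CCC(C)(OC)OC)(O[Si](CC)(CC)CC)C/C=C(\C)CO | intermediate
8 | [(2S,3S)-3-{(2R)-5,5-dimethoxy-2-(propan-2-yl)-2-[(triethylsilyl)oxy]hexyl}-2-methyloxiran-2-yl]methanol | CC(C)[C@](CCC(C)(OC)OC)(O[Si](CC)(CC)CC)C[C@@H]1O[C@@]1(C)CO | intermediate
9 | (2S,3R,5R)-8,8-dimethoxy-2-methyl-3-(phenylselanyl)-5-(propan-2-yl)-5-[(triethylsilyl)oxy]nonane-1,2-diol | CC(C)[C@](CCC(C)(OC)OC)(O[Si](CC)(CC)CC)C[C@@H]([Se]c1ccccc1)[C@@](C)(O)CO | intermediate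
10 | (2R,3E,5S)-8,8-dimethoxy-2-methyl-5-(propan-2-yl)-5-[(triethylsilyl)oxy]non-3-ene-1,2-diol | CC(C)[C@](CCC(C)(OC)OC)(O[Si](CC)(CC)CC)/C=C/[C@@](C)(O)CO | intermediate
11 | (2R,3E,5S)-2-hydroxy-8,8-dimethoxy-2-methyl-5-(propan-2-yl)-5-[(triethylsilyl)oxy]non-3-en-1-yl 4-methylbenzenesulfonate | CC(C)[C@](CCC(C)(OC)OC)(O[Si](CC)(CC)CC)/C=C/[C@@](C)(O)COS(=O)(=O)c1ccc(C)cc1 | intermediate
12 | (2R)-2-{(1E,3S)-6,6-dimethoxy-3-(propan-2-yl)-3-[(triethylsilyl)oxy]hept-1-en-1-yl}-2-methyloxirane | CC(C)[C@](CCC(C)(OC)OC)(O[Si](CC)(CC)CC)/C=C/[C@]1(C)CO1 | intermediate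
13 | (S)-(−)-citronellal, (3S)-3,7-dimethyloct-6-enal | C[C@@H](CCC=C(C)C)CC=O | starting material
14 | 2-[(2S)-2,6-dimethylhept-5-en-1-yl]-1,3-dithiane | C[C@@H](CCC=C(C)C)CC1SCCCS1 | intermediate
15 | 2-[(2S)-2,6-dimethylhept-5-en-1-yl]-2-lithio-1,3-dithiane | C[C@@H](CCC=C(C)C)CC1([Li])SCCCS1 | intermediate
16 | (2S,3E,5S)-1-{2-[(2S)-2,6-dimethylhept-5-en-1-yl]-1,3-dithian-2-yl}-8,8-dimethoxy-2-methyl-5-(propan-2-yl)-5-[(triethylsilyl)oxy]non-3-en-2-ol | CC(C)[C@](CCC(C)(OC)OC)(O[Si](CC)(CC)CC)/C=C/[C@@](C)(O)CC1(SCCCS1)C[C@@H](C)CCC=C(C)C | intermediate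
17 | (5S,6E,8S)-9-{2-[(2S)-2,6-dimethylhept-5-en-1-yl]-1,3-dithian-2-yl}-8-hydroxy-8-methyl-5-(propan-2-yl)-5-[(triethylsilyl)oxy]non-6-en-2-one | CC(C)[C@](CCC(C)=O)(O[Si](CC)(CC)CC)/C=C/[C@@](C)(O)CC1(SCCCS1)C[C@@H](C)CCC=C(C)C | intermediate
18 | (5S,6E,8S)-9-{2-[(2S)-2,6-dimethylhept-5-en-1-yl]-1,3-dithian-2-yl}-8-hydroxy-8-methyl-5-(propan-2-yl)-5-[(triethylsilyl)oxy]nona-1,6-dien-2-yl trifluoromethanesulfonate | CC(C)[C@](CCC(=C)OS(=O)(=O)C(F)(F)F)(O[Si](CC)(CC)CC)/C=C/[C@@](C)(O)CC1(SCCCS1)C[C@@H](C)CCC=C(C)C | intermediate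
19 | (5S,6E,8S,12S)-8-hydroxy-8,12,16-trimethyl-10-oxo-5-(propan-2-yl)-5-[(triethylsilyl)oxy]heptadeca-1,6,15-trien-2-yl trifluoromethanesulfonate | CC(C)[C@](CCC(=C)OS(=O)(=O)C(F)(F)F)(O[Si](CC)(CC)CC)/C=C/[C@@](C)(O)CC(=O)C[C@@H](C)CCC=C(C)C | intermediate
20 | (5S,6E,8S,12S)-5,8-dihydroxy-8,12,16-trimethyl-10-oxo-5-(propan-2-yl)heptadeca-1,6,15-trien-2-yl trifluoromethanesulfonate | CC(C)[C@](CCC(=C)OS(=O)(=O)C(F)(F)F)(O)/C=C/[C@@](C)(O)CC(=O)C[C@@H](C)CCC=C(C)C | intermediate
21 | (5S,6E,8S,12S)-5,8,15,16-tetrahydroxy-8,12,16-trimethyl-10-oxo-5-(propan-2-yl)heptadeca-1,6-dien-2-yl trifluoromethanesulfonate, both C15 epimers | CC(C)[C@](CCC(=C)OS(=O)(=O)C(F)(F)F)(O)/C=C/[C@@](C)(O)CC(=O)C[C@@H](C)CCC(O)C(C)(C)O | intermediate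
22 | (5S,6E,8S,12S)-5,8-dihydroxy-8,12-dimethyl-10,15-dioxo-5-(propan-2-yl)pentadeca-1,6-dien-2-yl trifluoromethanesulfonate | CC(C)[C@](CCC(=C)OS(=O)(=O)C(F)(F)F)(O)/C=C/[C@@](C)(O)CC(=O)C[C@@H](C)CCC=O | intermediate
23 | (1S,2E,4S,8S,11R)-1,4,11-trihydroxycembra-2,12(20)-dien-6-one, i.e. (3S,4E,6S,10R,13S)-3,6,10-trihydroxy-3,13-dimethyl-9-methylidene-6-(propan-2-yl)cyclotetradec-4-en-1-one | CC(C)[C@]1(O)/C=C/[C@@](C)(O)CC(=O)C[C@@H](C)CC[C@@H](O)C(=C)CC1 | intermediate
24 | (1S,2E,4S,8S,11R,12S)-1,12-epoxy-4,11-dihydroxycembr-2-en-6-one | CC(C)[C@]12/C=C/[C@@](C)(O)CC(=O)C[C@@H](C)CC[C@@H](O)[C@](C)(CC1)O2 | intermediate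
25 | CNP0176107.1, (1S,2R,5S,9S,10E,12S)-9-hydroxy-1,5,9-trimethyl-7-oxo-12-(propan-2-yl)-15-oxabicyclo[10.2.1]pentadec-10-en-2-yl formate | CC(C)[C@]12/C=C/[C@@](C)(O)CC(=O)C[C@@H](C)CC[C@@H](OC=O)[C@](C)(CC1)O2 | target

**Step count and risks**

Total step count: 18. Longest linear sequence: 17 steps (steps 1–8 and 10–18, from 1).

Steps most likely to fail:

1. Step 16. What may go wrong is poor facial selectivity at the C11 aldehyde, if the ligand on chromium cannot impose itself on the macrocyclic transition state. The fallback sets out from 22 and separates ring formation from stereocontrol. The ring is closed without the chiral ligand (CrCl2, NiCl2 cat., DMF, high dilution), and whatever forms as the (11S)-macrocyclic triol F1 is separated. F1 is then inverted at its secondary allylic carbinol by Mitsunobu esterification with formic acid (PPh3, DIAD, THF, 0 °C) to the (11R)-macrocyclic formate F2. Brief methanolysis of F2 (KHCO3, MeOH, 0 °C) comes back to the route at 23.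

2. Step 17. What may go wrong is diversion of the cation-like C12 intermediate before the C1 hydroxyl captures it: a 1,2-hydride shift from C11 to a ketone, or three-membered ring closure by the neighbouring C11 hydroxyl. The fallback sets out from 23 and avoids a free cation. Selenoetherification (PhSeCl, K2CO3, CH2Cl2, −78 °C) goes through a bridged seleniranium ion, which the C1 hydroxyl should open at C12 in the 5-exo mode to the phenylselanylmethyl oxolane F3. Radical deselenation of F3 (Bu3SnH, AIBN, toluene, 80 °C) turns the CH2SePh group into the C20 methyl and comes back to the route at 24.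

3. Step 15. What may go wrong is loss of site selectivity, that is osmylation of the C2=C3 alkene (possibly assisted by its two allylic hydroxyls) or of the enol triflate beside the terminal trisubstituted alkene. The fallback sets out from 20 and uses electrophilic epoxidation, which discriminates more strongly by alkene substitution. mCPBA (1 equiv, NaHCO3, CH2Cl2, −20 °C) should give the terminal trisubstituted epoxide F4. Periodic acid (THF/Et2O, 0 °C) cleaves F4 to the aldehyde and comes back to the route at 22.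

Further compounds
F1 | step 16 | (1S,2E,4S,8S,11S)-1,4,11-trihydroxycembra-2,12(20)-dien-6-one | CC(C)[C@]1(O)/C=C/[C@@](C)(O)CC(=O)C[C@@H](C)CC[C@H](O)C(=C)CC1
F2 | step 16 | (1S,2E,4S,8S,11R)-1,4-dihydroxy-6-oxocembra-2,12(20)-dien-11-yl formate | CC(C)[C@]1(O)/C=C/[C@@](C)(O)CC(=O)C[C@@H](C)CC[C@@H](OC=O)C(=C)CC1
F3 | step 17 | (1S,2E,4S,8S,11R,12S)-1,12-epoxy-4,11-dihydroxy-20-(phenylselanyl)cembr-2-en-6-one | CC(C)[C@]12/C=C/[C@@](C)(O)CC(=O)C[C@@H](C)CC[C@@H](O)[C@](C[Se]c3ccccc3)(CC1)O2
F4 | step 15 | 15,16-epoxide of 20, (5S,6E,8S,12S)-13-(3,3-dimethyloxiran-2-yl)-5,8-dihydroxy-8,12-dimethyl-10-oxo-5-(propan-2-yl)trideca-1,6-dien-2-yl trifluoromethanesulfonate | CC(C)[C@](CCC(=C)OS(=O)(=O)C(F)(F)F)(O)/C=C/[C@@](C)(O)CC(=O)C[C@@H](C)CCC1OC1(C)C
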